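Retrosynthesis: the two O-Si bonds are cut first. C3-O is then traced back to the C3=C4 alkene of a flav-3-ene, a formyl carbon is restored on C3, and ring C is opened at O1-C2 and C3-C4. Ring A is simplified at C8-prenyl and C4a-C4.
Enabling feature: O1, C8a, C4a and C4 of ring C form the ortho O-C=C-CHO array of a ring A salicylaldehyde. C2, C3 and ring B are the β-carbon, α-carbon and aryl group of a cinnamaldehyde, whose own CHO sits on C3 as a removable activator.
Forward order: ring A is dressed first (prenyl by lithiation between two OMOM groups, O7 silylated, C4 added by ortho-formylation). Ring B is bought ready-made, and ring C closes last in one domino step.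
Stereochemistry: C2 comes from face shielding of the cinnamaldehyde iminium ion by an (S)-diarylprolinol silyl ether. C3 comes from syn borylcupration of the flav-3-ene anti to the C2 aryl group, followed by oxidation with retention (2,3-trans).
Chemoselectivity: a copper-boryl species carries boron to C3 because it adds only to the aryl-conjugated C3=C4 bond, whereas a stoichiometric borane could not be relied on to spare the prenyl alkene.

Key step: step 7

Remark: flavan numbering (O1, C2-C4, C4a, C5-C8, C8a, ring B primed) is used for all bicyclic compounds.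
Assumption: the sense of induction follows the usual model for (S)-diarylprolinol silyl ethers (E, s-trans iminium ion, attack anti to the CPh2OSiMe3 group), which makes C2 of 15 (R). The (R)-catalyst is equally available if the sense has to be inverted.

Step 1
Reactants: 1 5-methoxyresorcinol
Product: 2 1-methoxy-3,5-bis(methoxymethoxy)benzene
Conditions: MOMCl (2.5 equiv), i-Pr2NEt (3 equiv), CH2Cl2, 0 °C to rt
Reagents that add atoms: chloromethyl methyl ether (MOMCl), COCCl
Why: Base-mediated O-alkylation of both phenols with the reactive α-chloro ether (MOM protection) masks the acidic protons and installs the two strongest ortho-directing groups on the ring.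

Step 2
Reactants: 2 1-methoxy-3,5-bis(methoxymethoxy)benzene, 3 prenyl bromide
Product: 5 5-methoxy-1,3-bis(methoxymethoxy)-2-(3-methylbut-2-enyl)benzene, via aryllithium 4 (not isolated)
Conditions: n-BuLi (1.1 equiv), THF, 0 °C, 1 h; then 3 (1.3 equiv), -78 °C to rt
Reagents that add atoms: none
Why: In this directed ortho-metalation the two chelating OMOM groups together steer n-BuLi to the carbon between them rather than to the OMOM/OMe-flanked positions, and aryllithium 4 then displaces bromide from the primary allylic carbon of 3 (SN2), fixing the prenyl group at the future C8.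

Step 3
Reactants: 5 5-methoxy-1,3-bis(methoxymethoxy)-2-(3-methylbut-2-enyl)benzene
Product: 6 5-methoxy-2-(3-methylbut-2-enyl)benzene-1,3-diol
Conditions: HCl (3 M aq, catalytic), MeOH, 40 °C
Reagents that add atoms: none
Why: Acid-catalysed acetal exchange with methanol frees both phenols, since acetal cleavage in dilute acid at mild temperature is much faster than the protonation of the trisubstituted alkene that would start chroman formation.

Step 4
Reactants: 6 5-methoxy-2-(3-methylbut-2-enyl)benzene-1,3-diol
Product: 7 5-methoxy-2-(3-methylbut-2-enyl)-3-(triisopropylsilyloxy)phenol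
Conditions: TIPSCl (1.0 equiv), imidazole (2 equiv), DMF, 0 °C to rt
Reagents that add atoms: triisopropylsilyl chloride (TIPSCl), CC(C)[Si](Cl)(C(C)C)C(C)C
Why: The two hydroxyl groups of 6 are equivalent, so silylation of either gives the same product, and over-silylation is held back by limiting TIPSCl and by the bulk of the first TIPS group pressing on the prenyl chain.

Step 5
Reactants: 7 5-methoxy-2-(3-methylbut-2-enyl)-3-(triisopropylsilyloxy)phenol
Product: 9 2-hydroxy-6-methoxy-3-(3-methylbut-2-enyl)-4-(triisopropylsilyloxy)benzaldehyde, via hydroxymethylphenol 8 (not isolated)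
Conditions: MgCl2 (anhydrous, 2 equiv), Et3N (4 equiv), (CH2O)n (6 equiv), THF, reflux; aq HCl work-up
Reagents that add atoms: paraformaldehyde (reacts as formaldehyde), C=O
Why: In the Casnati-Skattebøl ortho-formylation magnesium holds phenoxide and formaldehyde together, so the C-C bond can form only at the single free ortho carbon (future C4a) to give 8, which a second formaldehyde oxidises by hydride transfer, under conditions that harm neither the aryl TIPS ether nor the prenyl group.

Step 6
Reactants: 10 (E)-4-hydroxycinnamaldehyde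
Product: 11 (E)-4-(triisopropylsilyloxy)cinnamaldehyde
Conditions: TIPSCl (1.2 equiv), imidazole (2.5 equiv), CH2Cl2, 0 °C to rt
Reagents that add atoms: triisopropylsilyl chloride (TIPSCl), CC(C)[Si](Cl)(C(C)C)C(C)C
Why: This is a standard phenol silylation, with TIPS chosen over smaller silyl groups so that the aryl ether survives the alkoxide and methanol of step 9 and both silyl groups fall together in step 10.

Step 7
Reactants: 9 2-hydroxy-6-methoxy-3-(3-methylbut-2-enyl)-4-(triisopropylsilyloxy)benzaldehyde, 11 (E)-4-(triisopropylsilyloxy)cinnamaldehyde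
Product: 15 (2R)-5-methoxy-8-(3-methylbut-2-enyl)-7-(triisopropylsilyloxy)-2-[4-(triisopropylsilyloxy)phenyl]-2H-chromene-3-carbaldehyde, via iminium ion 12 (not isolated), via oxa-Michael enamine 13 (not isolated), via aldol iminium ion 14 (not isolated)
Conditions: (S)-2-[diphenyl(trimethylsilyloxy)methyl]pyrrolidine (20 mol %), 2-nitrobenzoic acid (20 mol %), 4 Å MS, toluene, rt, dark
Reagents that add atoms: none
Why: The amine condenses with the unhindered enal 11 to the E-configured iminium ion 12, whose face next to the CPh2OSiMe3 group is blocked, so the free phenol oxygen of 9 adds to the β-carbon from the open face and forms O1-C2 in enamine 13. The enamine carbon of 13 then attacks the neighbouring formyl group in a 6-(enolexo)-exo-trig aldol closure (C3-C4) to give 14, and loss of water with hydrolytic release of the amine delivers the conjugated chromene 15. The closest known reaction type is exactly this one, the diarylprolinol silyl ether catalysed oxa-Michael-aldol condensation of salicylaldehydes with cinnamaldehydes. C2 is the only lasting stereocentre and is controlled by the catalyst, while the transient centres C3 and C4 of 14 vanish on dehydration, the irreversible event that pulls the reversible oxa-Michael addition forward. The step needs one phenolic nucleophile and one iminium-forming aldehyde: O7 and O4' are silylated, the aldehyde of 9 is chelated, electron-rich and doubly ortho-substituted and so stays the acceptor, and the prenyl alkene is inert to both iminium ion and enamine. The acid co-catalyst speeds iminium formation and dehydration, and the sieves take up the water.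

Step 8
Reactants: 15 (2R)-5-methoxy-8-(3-methylbut-2-enyl)-7-(triisopropylsilyloxy)-2-[4-(triisopropylsilyloxy)phenyl]-2H-chromene-3-carbaldehyde
Product: 16 (2S)-5-methoxy-8-(3-methylbut-2-enyl)-7-(triisopropylsilyloxy)-2-[4-(triisopropylsilyloxy)phenyl]-2H-chromene
Conditions: RhCl(PPh3)3 (1.1 equiv), degassed toluene, 85 °C, dark
Reagents that add atoms: none
Why: In the Tsuji-Wilkinson decarbonylation monovalent rhodium inserts into the formyl C-H bond, extrudes CO and reductively eliminates the vinylic C3-H bond without touching C2 (only the CIP descriptor changes), and the stoichiometric complex permits a temperature low enough to keep the 2H-chromene from racemising by reversible electrocyclic ring opening.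

Step 9
Reactants: 16 (2S)-5-methoxy-8-(3-methylbut-2-enyl)-7-(triisopropylsilyloxy)-2-[4-(triisopropylsilyloxy)phenyl]-2H-chromene
Product: 18 (2R,3S)-5-methoxy-8-(3-methylbut-2-enyl)-7-(triisopropylsilyloxy)-2-[4-(triisopropylsilyloxy)phenyl]chroman-3-ol, via pinacol boronate 17 (not isolated)
Conditions: CuCl (5 mol %), SIMes·HCl (1,3-dimesitylimidazolinium chloride, 5 mol %), NaOt-Bu (15 mol %), B2pin2 (1.2 equiv), MeOH (2 equiv), THF, rt; then NaBO3·4H2O (5 equiv), THF/H2O, rt
Reagents that add atoms: sodium perborate (NaBO3·4H2O), [Na+].[O-]OB=O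
Why: In this copper-catalysed protoboration of an aryl-conjugated alkene, known for 2-aryl-2H-chromenes, the Cu-Bpin species adds syn across C3=C4 anti to the C2 aryl group with boron on C3 and copper on benzylic C4, methanol protonates the C4-Cu bond to give 17, the unconjugated prenyl alkene does not react, and perborate replaces boron by oxygen with retention to set the (3S), 2,3-trans alcohol.

Step 10
Reactants: 18 (2R,3S)-5-methoxy-8-(3-methylbut-2-enyl)-7-(triisopropylsilyloxy)-2-[4-(triisopropylsilyloxy)phenyl]chroman-3-ol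
Product: 19 (2R,3S)-2-(4-hydroxyphenyl)-5-methoxy-8-(3-methylbut-2-enyl)chroman-3,7-diol (8-prenylafzelechin 5-methyl ether)
Conditions: TBAF (2.4 equiv), AcOH (2.4 equiv), THF, 0 °C
Reagents that add atoms: none
Why: Fluoride cleaves both aryl silyl ethers, and the acetic acid buffer keeps the liberated 4'-phenol protonated so that C2 is not epimerised through a ring-opened quinone methide.

Compound list
1 | 5-methoxyresorcinol | COc1cc(O)cc(O)c1 | starting material
2 | 1-methoxy-3,5-bis(methoxymethoxy)benzene | COCOc1cc(OC)cc(OCOC)c1 | intermediate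
3 | prenyl bromide (1-bromo-3-methylbut-2-ene) | CC(C)=CCBr | starting material
4 | [4-methoxy-2,6-bis(methoxymethoxy)phenyl]lithium (not isolated) | COCOc1cc(OC)cc(OCOC)c1[Li] | intermediate
5 | 5-methoxy-1,3-bis(methoxymethoxy)-2-(3-methylbut-2-enyl)benzene | COCOc1cc(OC)cc(OCOC)c1CC=C(C)C | intermediate
6 | 5-methoxy-2-(3-methylbut-2-enyl)benzene-1,3-diol | COc1cc(O)c(CC=C(C)C)c(O)c1 | intermediate
7 | 5-methoxy-2-(3-methylbut-2-enyl)-3-(triisopropylsilyloxy)phenol | COc1cc(O)c(CC=C(C)C)c(O[Si](C(C)C)(C(C)C)C(C)C)c1 | intermediate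
8 | 2-(hydroxymethyl)-3-methoxy-6-(3-methylbut-2-enyl)-5-(triisopropylsilyloxy)phenol, present as its magnesium salt (not isolated) | COc1cc(O[Si](C(C)C)(C(C)C)C(C)C)c(CC=C(C)C)c(O)c1CO | intermediate
9 | 2-hydroxy-6-methoxy-3-(3-methylbut-2-enyl)-4-(triisopropylsilyloxy)benzaldehyde | COc1cc(O[Si](C(C)C)(C(C)C)C(C)C)c(CC=C(C)C)c(O)c1C=O | intermediate
10 | (E)-4-hydroxycinnamaldehyde | O=C/C=C/c1ccc(O)cc1 | starting material
11 | (E)-4-(triisopropylsilyloxy)cinnamaldehyde | O=C/C=C/c1ccc(O[Si](C(C)C)(C(C)C)C(C)C)cc1 | intermediate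
12 | iminium ion of 11 with the (S)-pyrrolidine catalyst, E at C=N and at C=C, 2-nitrobenzoate salt (not isolated) | C[Si](C)(C)OC(c1ccccc1)(c1ccccc1)[C@@H]1CCC/[N+]1=C\C=C\c1ccc(O[Si](C(C)C)(C(C)C)C(C)C)cc1.O=C([O-])c1ccccc1[N+](=O)[O-] | intermediate
13 | oxa-Michael adduct: (E)-enamine bearing the aryl ether of 9 at the former β-carbon, that carbon (S) by CIP and spatially as C2 of 15 (not isolated) | C[Si](C)(C)OC(c1ccccc1)(c1ccccc1)[C@@H]1CCCN1/C=C/[C@@H](c1ccc(O[Si](C(C)C)(C(C)C)C(C)C)cc1)Oc1c(C=O)c(OC)cc(O[Si](C(C)C)(C(C)C)C(C)C)c1CC=C(C)C | intermediate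
14 | ring-closed aldol adduct: 4-hydroxyflavan-3-ylmethylidene pyrrolidinium ion, C2 spatially as in 15, C3 and C4 transient and left undefined, 2-nitrobenzoate salt (not isolated) | C[Si](C)(C)OC(c1ccccc1)(c1ccccc1)[C@@H]1CCC[N+]1=CC1C(O)c2c(OC)cc(O[Si](C(C)C)(C(C)C)C(C)C)c(CC=C(C)C)c2O[C@@H]1c1ccc(O[Si](C(C)C)(C(C)C)C(C)C)cc1.O=C([O-])c1ccccc1[N+](=O)[O-] | intermediate
15 | (2R)-5-methoxy-8-(3-methylbut-2-enyl)-7-(triisopropylsilyloxy)-2-[4-(triisopropylsilyloxy)phenyl]-2H-chromene-3-carbaldehyde | COc1cc(O[Si](C(C)C)(C(C)C)C(C)C)c(CC=C(C)C)c2c1C=C(C=O)[C@@H](c1ccc(O[Si](C(C)C)(C(C)C)C(C)C)cc1)O2 | intermediate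
16 | (2S)-5-methoxy-8-(3-methylbut-2-enyl)-7-(triisopropylsilyloxy)-2-[4-(triisopropylsilyloxy)phenyl]-2H-chromene (flav-3-ene, C2 spatially unchanged) | COc1cc(O[Si](C(C)C)(C(C)C)C(C)C)c(CC=C(C)C)c2c1C=C[C@@H](c1ccc(O[Si](C(C)C)(C(C)C)C(C)C)cc1)O2 | intermediate
17 | (2S,3S)-3-(4,4,5,5-tetramethyl-1,3,2-dioxaborolan-2-yl) derivative of the 5-methoxy-8-prenyl-7,4'-bis(triisopropylsilyloxy)flavan, boron trans to the aryl group (not isolated) | COc1cc(O[Si](C(C)C)(C(C)C)C(C)C)c(CC=C(C)C)c2c1C[C@H](B1OC(C)(C)C(C)(C)O1)[C@@H](c1ccc(O[Si](C(C)C)(C(C)C)C(C)C)cc1)O2 | intermediate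
18 | (2R,3S)-5-methoxy-8-(3-methylbut-2-enyl)-7-(triisopropylsilyloxy)-2-[4-(triisopropylsilyloxy)phenyl]chroman-3-ol | COc1cc(O[Si](C(C)C)(C(C)C)C(C)C)c(CC=C(C)C)c2c1C[C@H](O)[C@@H](c1ccc(O[Si](C(C)C)(C(C)C)C(C)C)cc1)O2 | intermediate
19 | (2R,3S)-2-(4-hydroxyphenyl)-5-methoxy-8-(3-methylbut-2-enyl)chroman-3,7-diol (8-prenylafzelechin 5-methyl ether) | COc1cc(O)c(CC=C(C)C)c2c1C[C@H](O)[C@@H](c1ccc(O)cc1)O2 | target

Total step count: 10. Longest linear sequence: 9 steps (steps 1-5 and 7-10, from 1 to 19). Step 6 is the one-step side branch.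

Steps most likely to fail

**Step 8.**
- What may go wrong:
  - loss of enantiopurity through thermal or light-induced reversible electrocyclic opening of the 2H-chromene;
  - incomplete CO extrusion at the temperature that can be tolerated;
  - alkene migration induced by rhodium hydride.
- Fallback: the extra carbon is removed as CO2 by a radical route after C3=C4 has been saturated, so no chromene is ever heated.
  - From 15, Pinnick oxidation (NaClO2, NaH2PO4, large excess of 2-methyl-2-butene, t-BuOH/H2O, rt) should give the (2R)-2H-chromene-3-carboxylic acid F4.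
  - Carboxylate-directed hydrogenation with Ru(OAc)2(rac-binap) and H2 in MeOH at rt reduces only the conjugated alkene and gives the (2S)-chroman-3-carboxylic acid F5. Its C3 configuration does not matter.
  - N-Hydroxyphthalimide, DIC and catalytic DMAP in CH2Cl2 give the redox-active ester F6.
  - Irradiation with blue LEDs in DMAc with B2cat2 causes decarboxylative borylation. The planar C3 radical is trapped anti to the C2 aryl group and gives the catechol boronate F7.
  - Pinacol and Et3N convert F7 into 17, where the route is rejoined for the perborate oxidation.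

**Step 7.**
- What may go wrong:
  - slow turnover and erosion of enantioselectivity. The phenol is flanked by the prenyl chain, the acceptor aldehyde is electron-rich and doubly ortho-substituted, the donor-substituted iminium ion is a weak electrophile, and the oxa-Michael addition is reversible.
- Fallback: the same two bonds are made without asymmetric induction, and the absolute configuration is taken from a later kinetic resolution.
  - From 9 and 11, the small amine pyrrolidine (30 mol %) with benzoic acid in toluene at 40 °C should give the racemic chromene carbaldehyde F1.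
  - RhCl(PPh3)3 in refluxing toluene, now free of any configurational constraint, gives the racemic flav-3-ene F2.
  - Protoboration follows with CuCl, NaOt-Bu, a C2-symmetric chiral bisphosphine of the Ph-BPE type (enantiomer chosen so that the (2S)-alkene reacts faster), B2pin2 (0.55 equiv) and MeOH. It borylates that enantiomer only and leaves the (2R)-flav-3-ene F3 behind.
  - The route is rejoined at 17.

**Step 9.**
- What may go wrong:
  - addition with reversed regiochemistry, followed by β-aryloxide elimination and ring opening;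
  - sluggish addition to a very electron-rich and hindered styrene;
  - partial desilylation by alkoxide.
- Fallback: an uncatalysed hydroboration replaces the copper chemistry.
  - From 16, the reagent is disiamylborane F8, made from BH3·SMe2 and 2-methyl-2-butene (2 equiv) in THF at 0 °C.
  - This reagent is itself the stage at which hydroboration of a prenyl-type alkene stops, so it should not add to the side chain.
  - It places boron on the non-benzylic carbon of the cis-disubstituted styrene, anti to the aryl group, and gives the 3-(disiamylboryl)flavan F9.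
  - NaBO3·4H2O oxidation returns to 18.

Further compounds
F1 | step 7 | racemic 5-methoxy-8-(3-methylbut-2-enyl)-7-(triisopropylsilyloxy)-2-[4-(triisopropylsilyloxy)phenyl]-2H-chromene-3-carbaldehyde | COc1cc(O[Si](C(C)C)(C(C)C)C(C)C)c(CC=C(C)C)c2c1C=C(C=O)C(c1ccc(O[Si](C(C)C)(C(C)C)C(C)C)cc1)O2
F2 | step 7 | racemic 5-methoxy-8-(3-methylbut-2-enyl)-7-(triisopropylsilyloxy)-2-[4-(triisopropylsilyloxy)phenyl]-2H-chromene | COc1cc(O[Si](C(C)C)(C(C)C)C(C)C)c(CC=C(C)C)c2c1C=CC(c1ccc(O[Si](C(C)C)(C(C)C)C(C)C)cc1)O2
F3 | step 7 | (2R)-5-methoxy-8-(3-methylbut-2-enyl)-7-(triisopropylsilyloxy)-2-[4-(triisopropylsilyloxy)phenyl]-2H-chromene (slow-reacting enantiomer) | COc1cc(O[Si](C(C)C)(C(C)C)C(C)C)c(CC=C(C)C)c2c1C=C[C@H](c1ccc(O[Si](C(C)C)(C(C)C)C(C)C)cc1)O2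
F4 | step 8 | (2R)-5-methoxy-8-(3-methylbut-2-enyl)-7-(triisopropylsilyloxy)-2-[4-(triisopropylsilyloxy)phenyl]-2H-chromene-3-carboxylic acid | COc1cc(O[Si](C(C)C)(C(C)C)C(C)C)c(CC=C(C)C)c2c1C=C(C(=O)O)[C@@H](c1ccc(O[Si](C(C)C)(C(C)C)C(C)C)cc1)O2
F5 | step 8 | (2S)-5-methoxy-8-(3-methylbut-2-enyl)-7-(triisopropylsilyloxy)-2-[4-(triisopropylsilyloxy)phenyl]chroman-3-carboxylic acid, C3 undefined | COc1cc(O[Si](C(C)C)(C(C)C)C(C)C)c(CC=C(C)C)c2c1CC(C(=O)O)[C@@H](c1ccc(O[Si](C(C)C)(C(C)C)C(C)C)cc1)O2
F6 | step 8 | N-phthalimidoyl ester of F5, C3 undefined | COc1cc(O[Si](C(C)C)(C(C)C)C(C)C)c(CC=C(C)C)c2c1CC(C(=O)ON1C(=O)c3ccccc3C1=O)[C@@H](c1ccc(O[Si](C(C)C)(C(C)C)C(C)C)cc1)O2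
F7 | step 8 | (2S,3S)-3-(1,3,2-benzodioxaborol-2-yl) analogue of 17 | COc1cc(O[Si](C(C)C)(C(C)C)C(C)C)c(CC=C(C)C)c2c1C[C@H](B1Oc3ccccc3O1)[C@@H](c1ccc(O[Si](C(C)C)(C(C)C)C(C)C)cc1)O2
F8 | step 9 | disiamylborane, bis(3-methylbutan-2-yl)borane | CC(C)C(C)BC(C)C(C)C
F9 | step 9 | (2S,3S)-3-[bis(3-methylbutan-2-yl)boryl] analogue of 17 | COc1cc(O[Si](C(C)C)(C(C)C)C(C)C)c(CC=C(C)C)c2c1C[C@H](B(C(C)C(C)C)C(C)C(C)C)[C@@H](c1ccc(O[Si](C(C)C)(C(C)C)C(C)C)cc1)O2
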